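**Strategy**

Everything rests on taking C3 out of the oxepine ring. C3 sits between C2, which is bonded to O1, and C4, so without it the seven-membered ring shrinks to the pyran of a 4H-chromene and the O1–C2=C enol ether appears. In one operation dibromocarbene adds to that alkene and the fused dibromocyclopropane opens: C3 is inserted, the C2–C3 and C3–C4 bonds form, the pyran becomes the 2,5-dihydrooxepine with its alkene at C3=C4, and a bromine is left on C3 for the methyl group. The precursor is 5,7-bis(methoxymethoxy)-4H-chromene from phloroglucinol and acrylic acid; the acyl chain is attached later at C7 by directed lithiation.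

Key step: step 5

Remark on the chemistry: the target has no stereocentre. Compounds 5, 6, 9 and 16 form as racemates and their stereocentres are lost again, so no step needs stereocontrol. Atom labels O1 to C9a follow the 1-benzoxepine numbering of the target unless chromene numbering is stated.

**Route**

Step 1
Reactants: 1 phloroglucinol; 2 acrylic acid
Product: 3 5,7-dihydroxychroman-2-one
Conditions: Amberlyst-15 (sulfonic acid resin), toluene, reflux, Dean–Stark, excess of 1
Reagents that add atoms: none
Why: Acid-catalysed Friedel–Crafts conjugate addition of the C-nucleophilic phloroglucinol to acrylic acid followed by lactonisation onto the neighbouring phenol should give the dihydrocoumarin; the threefold symmetry of 1 allows one regioisomer only and the excess of 1 limits a second annulation.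

Step 2
Reactants: 3 5,7-dihydroxychroman-2-one
Product: 4 5,7-bis(methoxymethoxy)chroman-2-one
Conditions: MOMCl, iPr2NEt, CH2Cl2, 0 °C → rt
Reagents that add atoms: chloromethyl methyl ether (MOMCl), COCCl
Why: O-alkylation of both phenols with the reactive α-chloro ether under a non-nucleophilic amine base (methoxymethyl ether formation) should leave the aryl lactone untouched.

Step 3
Reactants: 4 5,7-bis(methoxymethoxy)chroman-2-one
Product: 5 5,7-bis(methoxymethoxy)chroman-2-ol (racemic lactol)
Conditions: iBu2AlH (DIBAL-H, 1.1 equiv), CH2Cl2, −78 °C; aq. potassium sodium tartrate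
Reagents that add atoms: none
Why: Partial reduction of a lactone with one equivalent of the aluminium hydride at −78 °C stops at the aluminium hemiacetal and gives the lactol on work-up; the new C2 centre is uncontrolled and is destroyed in step 4.

Step 4
Reactants: 5 5,7-bis(methoxymethoxy)chroman-2-ol
Product: 7 5,7-bis(methoxymethoxy)-4H-chromene, via anomeric mesylate 6 (not isolated)
Conditions: MsCl, Et3N (excess), CH2Cl2, −20 °C → reflux; chromatography on Et3N-washed silica
Reagents that add atoms: none
Why: Sulfonylation of the lactol hydroxyl and amine-induced elimination of methanesulfonate (the lactol-to-cyclic-enol-ether dehydration used for glycals) should give the 4H-chromene under basic conditions that both the methoxymethyl ethers and the acid-sensitive enol ether tolerate.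

Step 5
Reactants: 7 5,7-bis(methoxymethoxy)-4H-chromene; 8 bromoform
Product: 10 3-bromo-6,8-bis(methoxymethoxy)-2,5-dihydro-1-benzoxepine, via dibromocyclopropane 9 (not isolated)
Conditions: 50% aq NaOH, BnEt3NCl (cat.), toluene, 0 °C → rt; separate, dry, evaporate under high vacuum; then AgOCOCF3 (added last, slowly), Et3SiH (10 equiv), 2,6-di-tert-butyl-4-methylpyridine, CH2Cl2 (0.02 M), −40 °C → rt, dark
Reagents that add atoms: none
Why: Proposed new method: the enol ether alkene of 7 (chromene C2=C3) is its only electron-rich alkene, so dibromocarbene made under phase-transfer conditions should add to it in a cheletropic [2+1] step to give the cis-fused dibromocyclopropane 9; silver trifluoroacetate should then remove the endo bromide while the ring-fusion bond opens in a disrotatory two-electron electrocyclic process, and triethylsilane should reduce the cyclic allyl cation that results. The closest known reaction type is the silver-promoted ring expansion of dibromocarbene adducts of glycals and other cyclic enol ethers, where the same cation is caught by an alcohol or a carboxylate; capture by a silane hydride is the untested part and is modelled on Ferrier-type reductions, in which an allylic oxocarbenium ion takes hydride at the carbon next to oxygen. The seven-membered ring is closed by ring expansion, that is by insertion of the carbene carbon into the former C2–C3 bond of the pyran, and not by an end-to-end cyclisation. No stereocentre remains in 10, because both ring-fusion centres of racemic 9 end as sp2 carbon or CH2 and the C3=C4 alkene can only be cis inside the ring. The step needs hydride at C2 and not at C4, at the arene of a second molecule or in place of loss of a C5 proton; the O1 lone pair concentrates the charge at C2, and a large excess of silane at high dilution should outrun the other pathways. Trifluoroacetate is chosen as counter-ion because its silyl ester is too weak a Lewis acid to attack the methoxymethyl ethers and because an anomeric trifluoroacetate, if it forms, should ionise again.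

Step 6
Reactants: 10 3-bromo-6,8-bis(methoxymethoxy)-2,5-dihydro-1-benzoxepine
Product: 11 6,8-bis(methoxymethoxy)-3-methyl-2,5-dihydro-1-benzoxepine
Conditions: MeZnCl (2 equiv), Pd(PPh3)4 (5 mol%), THF, 50 °C
Reagents that add atoms: methylzinc chloride, C[Zn]Cl
Why: Negishi cross-coupling (oxidative addition of the vinyl C–Br bond to zerovalent palladium, transmetalation from zinc, reductive elimination) should replace bromine by methyl without moving the alkene, and the mild organozinc leaves the acetals and the allylic aryl ether alone.

Step 7
Reactants: 12 3-(3,4-dihydroxyphenyl)propanoic acid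
Product: 13 3-(3,4-dihydroxyphenyl)-N-methoxy-N-methylpropanamide
Conditions: MeNHOMe·HCl, EDC·HCl, HOBt, N-methylmorpholine, DMF, 0 °C → rt, under N2
Reagents that add atoms: N,O-dimethylhydroxylamine hydrochloride, CNOC.Cl
Why: Carbodiimide amide coupling through the hydroxybenzotriazole active ester should acylate the amine, a far better nucleophile than the catechol hydroxyls, so the acid needs no prior protection.

Step 8
Reactants: 13 3-(3,4-dihydroxyphenyl)-N-methoxy-N-methylpropanamide
Product: 14 3-[3,4-bis(methoxymethoxy)phenyl]-N-methoxy-N-methylpropanamide
Conditions: MOMCl, iPr2NEt, CH2Cl2, 0 °C → rt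
Reagents that add atoms: chloromethyl methyl ether (MOMCl), COCCl
Why: Methoxymethyl ether formation on both catechol oxygens with amine base is routine and puts the same acid-labile group on all four phenols of the final skeleton.

Step 9
Reactants: 11 6,8-bis(methoxymethoxy)-3-methyl-2,5-dihydro-1-benzoxepine; 14 3-[3,4-bis(methoxymethoxy)phenyl]-N-methoxy-N-methylpropanamide
Product: 17 3-[3,4-bis(methoxymethoxy)phenyl]-1-[6,8-bis(methoxymethoxy)-3-methyl-2,5-dihydro-1-benzoxepin-7-yl]propan-1-one, via aryllithium 15 (not isolated), via lithium hemiaminal adduct 16 (not isolated)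
Conditions: n-BuLi (1.1 equiv), THF, −20 → 0 °C; then 14, −78 → 0 °C; then H2O
Reagents that add atoms: none
Why: Directed ortho-metalation should remove C7–H, which lies between two lithium-coordinating methoxymethoxy groups, in preference to C9–H (one such neighbour) and to the allylic C2 and C5 hydrogens, and acylation of 15 by the N-methoxy-N-methylamide (Weinreb ketone synthesis) stops at the chelated adduct 16, which gives the ketone on work-up.

Step 10
Reactants: 17 3-[3,4-bis(methoxymethoxy)phenyl]-1-[6,8-bis(methoxymethoxy)-3-methyl-2,5-dihydro-1-benzoxepin-7-yl]propan-1-one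
Product: 18 1-(6,8-dihydroxy-3-methyl-2,5-dihydro-1-benzoxepin-7-yl)-3-(3,4-dihydroxyphenyl)propan-1-one (CNP0203471.0)
Conditions: HCl (2 M in MeOH), MeOH/THF, rt → 40 °C
Reagents that add atoms: none
Why: Acid-catalysed acetal exchange with methanol should remove all four methoxymethyl groups as dimethoxymethane; the C6 phenol cannot add to the C3=C4 alkene because the resulting chroman would be an impossibly strained bridge across the oxepine ring, and dilute acid near room temperature should leave the allylic aryl ether and the alkene in place.

**Compound list**

1 | phloroglucinol | Oc1cc(O)cc(O)c1 | starting material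
2 | acrylic acid | C=CC(=O)O | starting material
3 | 5,7-dihydroxychroman-2-one | O=C1CCc2c(O)cc(O)cc2O1 | intermediate
4 | 5,7-bis(methoxymethoxy)chroman-2-one | COCOc1cc(OCOC)c2c(c1)OC(=O)CC2 | intermediate
5 | 5,7-bis(methoxymethoxy)chroman-2-ol (racemic) | COCOc1cc(OCOC)c2c(c1)OC(O)CC2 | intermediate
6 | 5,7-bis(methoxymethoxy)chroman-2-yl methanesulfonate (racemic, not isolated) | COCOc1cc(OCOC)c2c(c1)OC(OS(C)(=O)=O)CC2 | intermediate
7 | 5,7-bis(methoxymethoxy)-4H-chromene | COCOc1cc(OCOC)c2c(c1)OC=CC2 | intermediate
8 | bromoform | BrC(Br)Br | starting material
9 | 1,1-dibromo-4,6-bis(methoxymethoxy)-1,1a,7,7a-tetrahydrocyclopropa[b]chromene (cis-fused, racemic, one enantiomer written, not isolated) | COCOc1cc(OCOC)c2c(c1)O[C@@H]3[C@H](C2)C3(Br)Br | intermediate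
10 | 3-bromo-6,8-bis(methoxymethoxy)-2,5-dihydro-1-benzoxepine | COCOc1cc(OCOC)c2c(c1)OCC(Br)=CC2 | intermediate
11 | 6,8-bis(methoxymethoxy)-3-methyl-2,5-dihydro-1-benzoxepine | COCOc1cc(OCOC)c2c(c1)OCC(C)=CC2 | intermediate
12 | 3-(3,4-dihydroxyphenyl)propanoic acid (dihydrocaffeic acid) | O=C(O)CCc1ccc(O)c(O)c1 | starting material
13 | 3-(3,4-dihydroxyphenyl)-N-methoxy-N-methylpropanamide | CON(C)C(=O)CCc1ccc(O)c(O)c1 | intermediate
14 | 3-[3,4-bis(methoxymethoxy)phenyl]-N-methoxy-N-methylpropanamide | CON(C)C(=O)CCc1ccc(OCOC)c(OCOC)c1 | intermediate
15 | 7-lithio-6,8-bis(methoxymethoxy)-3-methyl-2,5-dihydro-1-benzoxepine (not isolated) | COCOc1c([Li])c(OCOC)c2c(c1)OCC(C)=CC2 | intermediate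
16 | lithium 3-[3,4-bis(methoxymethoxy)phenyl]-1-[6,8-bis(methoxymethoxy)-3-methyl-2,5-dihydro-1-benzoxepin-7-yl]-1-[methoxy(methyl)amino]propan-1-olate (racemic, not isolated) | COCOc1c(C(O[Li])(N(C)OC)CCc3ccc(OCOC)c(OCOC)c3)c(OCOC)c2c(c1)OCC(C)=CC2 | intermediate
17 | 3-[3,4-bis(methoxymethoxy)phenyl]-1-[6,8-bis(methoxymethoxy)-3-methyl-2,5-dihydro-1-benzoxepin-7-yl]propan-1-one | COCOc1c(C(=O)CCc3ccc(OCOC)c(OCOC)c3)c(OCOC)c2c(c1)OCC(C)=CC2 | intermediate
18 | 1-(6,8-dihydroxy-3-methyl-2,5-dihydro-1-benzoxepin-7-yl)-3-(3,4-dihydroxyphenyl)propan-1-one (CNP0203471.0) | CC1=CCc2c(cc(O)c(C(=O)CCc3ccc(O)c(O)c3)c2O)OC1 | target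

**Step count and risks**

Total step count: 10. Longest linear sequence: 8 steps (steps 1 to 6, 9 and 10); steps 7 and 8 prepare the side-chain fragment.

Steps most likely to fail:

1. Step 5, the one step that goes beyond established chemistry. The silane may reduce the silver salt before bromide abstraction. The allyl cation may alkylate the electron-rich arene of a second molecule. The cation may also lose a C5 proton to give the fully unsaturated benzoxepin. The fallback uses known chemistry and sets out from 7. The carbene addition is run as in step 5, but the cyclopropane 9 is isolated on base-washed silica. Heating 9 with AgOAc and NaOAc in methanol/toluene is the established silver-promoted ring expansion with alcohol capture. It should give the mixed acetal 3-bromo-2-methoxy-6,8-bis(methoxymethoxy)-2,5-dihydro-1-benzoxepine F1 (racemic). Ionic reduction of that acetal with Et3SiH and BF3·OEt2 in CH2Cl2 at −78 °C, as practised on 2-alkoxychromans and glycosides, should remove the methoxy group. Short exposure at that temperature should spare the methoxymethyl ethers. The fallback comes back to the route at 10.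

2. Step 4. Sulfonylation may occur at the phenol of the ring-opened hydroxy aldehyde tautomer instead of the lactol hydroxyl. The enol ether may also hydrolyse or oligomerise during isolation. The fallback sets out from lactone 4, so step 3 is no longer needed. Enolisation with KN(SiMe3)2 in THF at −78 °C in the presence of N-phenylbis(trifluoromethanesulfonimide) should give the ketene acetal triflate 5,7-bis(methoxymethoxy)-4H-chromen-2-yl trifluoromethanesulfonate F2. Palladium-catalysed formate reduction (Pd(OAc)2, PPh3, HCO2H, Bu3N, DMF, 40 °C) should then replace the triflate by hydrogen with no acidic stage. The fallback comes back to the route at 7.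

3. Step 9. The hindered aryllithium may take a proton from the enolisable amide instead of adding, returning 11. Lithiation may also be incomplete or occur partly at C9. The fallback sets out from 14 and 11. Reduction of 14 with iBu2AlH in THF at −78 °C should give 3-[3,4-bis(methoxymethoxy)phenyl]propanal F3. The aryllithium 15, made from 11 as in step 9, should add to this more electrophilic partner at −78 °C. The product would be 3-[3,4-bis(methoxymethoxy)phenyl]-1-[6,8-bis(methoxymethoxy)-3-methyl-2,5-dihydro-1-benzoxepin-7-yl]propan-1-ol F4 (racemic). Oxidation with Dess–Martin periodinane and NaHCO3 in CH2Cl2 should give the ketone, which is the return to the route at 17.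

**Further compounds**

F1 | step 5 | 3-bromo-2-methoxy-6,8-bis(methoxymethoxy)-2,5-dihydro-1-benzoxepine (racemic) | COCOc1cc(OCOC)c2c(c1)OC(OC)C(Br)=CC2
F2 | step 4 | 5,7-bis(methoxymethoxy)-4H-chromen-2-yl trifluoromethanesulfonate | COCOc1cc(OCOC)c2c(c1)OC(OS(=O)(=O)C(F)(F)F)=CC2
F3 | step 9 | 3-[3,4-bis(methoxymethoxy)phenyl]propanal | O=CCCc1ccc(OCOC)c(OCOC)c1
F4 | step 9 | 3-[3,4-bis(methoxymethoxy)phenyl]-1-[6,8-bis(methoxymethoxy)-3-methyl-2,5-dihydro-1-benzoxepin-7-yl]propan-1-ol (racemic) | COCOc1c(C(O)CCc3ccc(OCOC)c(OCOC)c3)c(OCOC)c2c(c1)OCC(C)=CC2
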